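**Strategy.** Ring A of the target (C1, C2, C3, C4, C4a, C8a; ketone at C2) is cut across C1–C8a and C4–C4a. A 2-silyloxybuta-1,3-diene supplies C1–C4 and one C(CH3)=CH edge of flat, achiral 2,5-dimethyl-1,4-benzoquinone supplies C8a and C4a, so that the two para methyl groups of the quinone become the C8a and C6 methyl groups of ring B. One catalytic enantioselective Diels–Alder reaction forms both bonds and the angular quaternary centre. The enedione it leaves in ring B is then used up: it corrects C4a, relays chirality to C6 through an Ireland–Claisen shift, and vanishes. The side chain enters last at C1.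

Key step: step 5

Remark: bicyclic intermediates carry the locants of the target (C1 side-chain carbon, C2 ketone carbon, C4a ring-fusion CH, C6 quaternary carbon of ring B, C8a angular carbon). The sense of induction in step 5 is assumed from the accepted binding model of the catalyst (carbonyl lone pair syn to the α-C–H on boron, one face of the bound C=C covered by an aryl group); it was derived by hand and is not certain.

Step 1
Reactants: 1 (R)-2-methylglycidol; 2 allylmagnesium bromide
Product: 3 (S)-2-methylhex-5-ene-1,2-diol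
Conditions: allylMgBr (2.5 equiv), CuI (10 mol %), THF, −30 to 0 °C; aq. NH4Cl
Reagents that add atoms: allylmagnesium bromide, C=CC[Mg]Br
Why: Copper-catalysed SN2 opening of the 2,2-disubstituted epoxide at its CH2 terminus by the Grignard reagent (the first equivalent is consumed by the hydroxyl group); the quaternary stereocentre is not a reaction site and is retained.

Step 2
Reactants: 3 (S)-2-methylhex-5-ene-1,2-diol; 4 2,2-dimethoxypropane
Product: 5 (S)-4-(but-3-en-1-yl)-2,2,4-trimethyl-1,3-dioxolane
Conditions: Me2C(OMe)2, pyridinium p-toluenesulfonate (5 mol %), CH2Cl2, rt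
Reagents that add atoms: 2,2-dimethoxypropane, COC(C)(C)OC
Why: Acid-catalysed transketalisation closes the five-membered acetonide on the 1,2-diol without touching the stereocentre.

Step 3
Reactants: 5 (S)-4-(but-3-en-1-yl)-2,2,4-trimethyl-1,3-dioxolane; 6 ozone
Product: 8 (S)-3-(2,2,4-trimethyl-1,3-dioxolan-4-yl)propanal, via ozonide 7 (not isolated)
Conditions: O3, CH2Cl2, −78 °C; then PPh3, −78 °C to rt
Reagents that add atoms: ozone, [O-][O+]=O
Why: Ozonolysis of the terminal alkene with reductive phosphine work-up of the ozonide gives the aldehyde; the acetonide is inert.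

Step 4
Reactants: 9 but-3-en-2-one; 10 triisopropylsilyl trifluoromethanesulfonate
Product: 11 2-(triisopropylsilyloxy)buta-1,3-diene
Conditions: iPr3SiOTf (1.05 equiv), Et3N (1.3 equiv), CH2Cl2, 0 °C to rt
Reagents that add atoms: triisopropylsilyl trifluoromethanesulfonate, CC(C)[Si](C(C)C)(C(C)C)OS(=O)(=O)C(F)(F)F
Why: Soft enolisation and O-silylation of the methyl ketone (silyl enol ether formation) give the cross-conjugated 2-silyloxy diene.

Step 5
Reactants: 11 2-(triisopropylsilyloxy)buta-1,3-diene; 12 2,5-dimethyl-1,4-benzoquinone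
Product: 13 cis-fused 6,8a-dimethyl-2-(triisopropylsilyloxy)-1,4,4a,8a-tetrahydronaphthalene-5,8-dione (4a-H cis to 8a-CH3; C8a configured as in the target)
Conditions: (S)-3,3-diphenyl-1-(2-methylphenyl)tetrahydro-1H,3H-pyrrolo[1,2-c][1,3,2]oxazaborole (20 mol %) activated with HN(SO2CF3)2 (20 mol %), 11 (1.5 equiv), CH2Cl2, −78 °C
Reagents that add atoms: 2,5-dimethyl-1,4-benzoquinone, CC1=CC(=O)C(C)=CC1=O
Why: The protonated oxazaborolidine binds one quinone carbonyl (the future C5=O) through the lone pair syn to its α-C–H, which makes the methyl-bearing carbon (future C8a) the electrophilic β-terminus; the CH2 terminus of the diene next to C–OSi, the more nucleophilic one, bonds there in a concerted, asynchronous, endo [4+2] cycloaddition (Diels–Alder reaction; closest known type: oxazaborolidinium-catalysed additions of 2-silyloxybutadienes to alkylated benzoquinones). Ring A closes as a six-membered carbocycle by intermolecular cycloaddition of a 4π and a 2π component, suprafacial on both, so 4a-H and 8a-CH3 come out cis. The absolute configuration at C8a is set by the catalyst, whose aryl group covers one face of the bound C=C; C4a follows from the suprafacial addition and is corrected in step 6. Site selectivity is not an issue because the two C(CH3)=CH bonds of the quinone are equivalent by symmetry. Regioselectivity is secured by the match of the nucleophilic diene terminus with the β-carbon of the bound enone, which puts the silyloxy carbon at C2. Facial selectivity is the task of the catalyst.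

Step 6
Reactants: 13 cis-fused enedione
Product: 14 trans-fused 6,8a-dimethyl-2-(triisopropylsilyloxy)-1,4,4a,8a-tetrahydronaphthalene-5,8-dione (4a-H anti to 8a-CH3)
Conditions: DBU (0.2 equiv), CH2Cl2, 0 °C to rt
Reagents that add atoms: none
Why: Base-mediated epimerisation at C4a through the C5 enolate should converge on the trans-fused enedione, the usual thermodynamic outcome for angularly methylated quinone adducts; C8a is quaternary, so neither aromatisation nor loss of its configuration is possible.

Step 7
Reactants: 14 trans-fused enedione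
Product: 15 trans-fused 5-hydroxy-6,8a-dimethyl-2-(triisopropylsilyloxy)-4,4a,5,8a-tetrahydronaphthalen-8(1H)-one (5-OH drawn cis to 8a-CH3)
Conditions: NaBH4 (1.0 equiv), CeCl3·7H2O (1.1 equiv), MeOH/CH2Cl2, −78 °C
Reagents that add atoms: none
Why: Luche 1,2-reduction is expected at C5, the carbonyl next to the C4a methine, because the C8 carbonyl is neopentylic and deactivated as a β-methyl enone; the carbinol configuration is irrelevant since this oxygen is removed in step 9.

Step 8
Reactants: 15 γ-hydroxy enone; 16 acetic anhydride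
Product: 17 5-O-acetate of 15
Conditions: Ac2O, pyridine, 4-(dimethylamino)pyridine (cat.), CH2Cl2, rt
Reagents that add atoms: acetic anhydride, CC(=O)OC(C)=O
Why: Acylation of the secondary allylic alcohol turns the C5 oxygen into a leaving group for the reductive step.

Step 9
Reactants: 17 γ-acetoxy enone
Product: 19 trans-fused 6,8a-dimethyl-2-(triisopropylsilyloxy)-4,4a,5,8a-tetrahydronaphthalen-8(1H)-one, via deconjugated C5=C6 enone 18 (not isolated)
Conditions: SmI2 (2.5 equiv), THF/MeOH, −78 °C; then DBU (0.5 equiv), CH2Cl2, rt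
Reagents that add atoms: none
Why: Samarium diiodide reduces the γ-acetoxy enone with loss of acetate (reductive elimination through the samarium dienolate) and DBU moves the double bond back into conjugation; C4a is not involved and stays trans.

Step 10
Reactants: 19 trans-fused enone
Product: 20 trans-fused 6,8a-dimethyl-2-(triisopropylsilyloxy)-1,4,4a,5,8,8a-hexahydronaphthalen-8-ol (8-OH cis to 8a-CH3)
Conditions: NaBH4, CeCl3·7H2O, MeOH, −40 °C
Reagents that add atoms: none
Why: Luche reduction in which hydride should add to C8 from the face opposite the axial 8a-methyl group (axial attack, as in decalones with an adjacent angular methyl), giving the equatorial alcohol cis to that methyl.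

Step 11
Reactants: 20 allylic alcohol; 21 benzyloxyacetyl chloride
Product: 22 8-O-(benzyloxyacetyl) ester of 20
Conditions: BnOCH2COCl (1.5 equiv), pyridine, 4-(dimethylamino)pyridine (cat.), CH2Cl2, 0 °C to rt
Reagents that add atoms: benzyloxyacetyl chloride, O=C(Cl)COCc1ccccc1
Why: Nucleophile-catalysed acylation of the hindered secondary alcohol installs the glycolate needed for the sigmatropic step.

Step 12
Reactants: 22 allylic glycolate
Product: 25 (S)-2-(benzyloxy)-2-[trans-fused 6,8a-dimethyl-2-(triisopropylsilyloxy)-1,4,4a,5,6,8a-hexahydronaphthalen-6-yl]acetic acid (acid side chain cis to 8a-CH3), via silyl ketene acetal 23 (not isolated), via trimethylsilyl ester 24 (not isolated)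
Conditions: LiN(SiMe3)2 (1.5 equiv), Me3SiCl/Et3N, THF, −78 °C to 65 °C; then dilute aq. HCl
Reagents that add atoms: none
Why: Ireland–Claisen rearrangement: the chelated lithium enolate (O-metal and OBn cis) is trapped as its silyl ketene acetal, and the suprafacial [3,3] shift transfers the C8 carbinol configuration to the new quaternary C6 (side chain cis to the 8a-methyl, 6-methyl trans), while a boat-like transition state that keeps the ketene acetal away from the axial 8a-methyl should set the benzyloxy-bearing carbon as (S).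

Step 13
Reactants: 25 α-benzyloxy acid
Product: 26 (S)-2-(benzyloxy)-2-[trans-fused 6,8a-dimethyl-2-(triisopropylsilyloxy)-1,4,4a,5,6,8a-hexahydronaphthalen-6-yl]ethanol
Conditions: LiAlH4, THF, 0 °C to rt; aq. potassium sodium tartrate
Reagents that add atoms: none
Why: Hydride reduction of the carboxylic acid to the primary alcohol; silyl enol ether, benzyl ether and the ring alkene are inert to LiAlH4.

Step 14
Reactants: 26 silyl enol ether
Product: 27 trans-fused 6-[(S)-1-(benzyloxy)-2-hydroxyethyl]-6,8a-dimethyl-4a,5,6,8a-tetrahydronaphthalen-2(1H)-one (C3=C4 and C7=C8)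
Conditions: Pd(OAc)2 (1.1 equiv), MeCN/DMSO, 40 °C
Reagents that add atoms: none
Why: Saegusa–Ito oxidation of the regiodefined silyl enol ether gives the C3=C4 enone, which leaves C1 as the only enolisable position of ring A.

Step 15
Reactants: 27 ring-A enone; 8 (S)-3-(2,2,4-trimethyl-1,3-dioxolan-4-yl)propanal; 16 acetic anhydride
Product: 29 trans-fused 6-[(S)-2-acetoxy-1-(benzyloxy)ethyl]-6,8a-dimethyl-1-{3-[(S)-2,2,4-trimethyl-1,3-dioxolan-4-yl]propylidene}-4a,5,6,8a-tetrahydronaphthalen-2(1H)-one (alkene geometry immaterial), via bis-acetate 28 (not isolated)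
Conditions: LiN(iPr)2 (2.3 equiv), THF, −78 °C; 8 (1.3 equiv); Ac2O (3 equiv), −78 to 0 °C; DBU (3 equiv), rt
Reagents that add atoms: (S)-3-(2,2,4-trimethyl-1,3-dioxolan-4-yl)propanal, C[C@]1(CCC=O)COC(C)(C)O1; acetic anhydride, CC(=O)OC(C)=O
Why: Kinetic α′-deprotonation at C1 and aldol addition to the aldehyde, acetylation of both lithium alkoxides in the flask and base-induced E1cB loss of acetate (aldol condensation) give the exocyclic enone; the aldol stereocentres are erased.

Step 16
Reactants: 29 cross-conjugated dienone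
Product: 30 (1R,4aS,6S,8aS)-6-[(S)-2-acetoxy-1-hydroxyethyl]-6,8a-dimethyl-1-{3-[(S)-2,2,4-trimethyl-1,3-dioxolan-4-yl]propyl}octahydronaphthalen-2(1H)-one
Conditions: H2 (1 atm), 10% Pd/C, EtOAc/EtOH, rt
Reagents that add atoms: none
Why: Heterogeneous hydrogenation saturates the three C=C bonds and cleaves the benzyl ether; hydrogen should add to the exocyclic alkene from the face opposite the axial 8a-methyl group, which places the side chain equatorial and cis to that methyl, expected also to be the more stable epimer.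

Step 17
Reactants: 30 acetate acetonide
Product: 32 (1R,4aS,6S,8aS)-6-[(1S)-1,2-dihydroxyethyl]-1-[(4S)-4,5-dihydroxy-4-methylpentyl]-6,8a-dimethyloctahydronaphthalen-2(1H)-one (target), via acetonide triol 31 (not isolated)
Conditions: K2CO3, MeOH, rt; then 2 M aq. HCl, THF, rt
Reagents that add atoms: none
Why: Base-catalysed methanolysis of the acetate (the base also lets C1 equilibrate towards the equatorial epimer) followed by acid hydrolysis of the acetonide releases the target.

**Compound list**

1 | (R)-2-methylglycidol, (R)-(2-methyloxiran-2-yl)methanol | C[C@@]1(CO)CO1 | starting material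
2 | allylmagnesium bromide | C=CC[Mg]Br | starting material
3 | (S)-2-methylhex-5-ene-1,2-diol | C[C@@](O)(CO)CCC=C | intermediate
4 | 2,2-dimethoxypropane | COC(C)(C)OC | starting material
5 | (S)-4-(but-3-en-1-yl)-2,2,4-trimethyl-1,3-dioxolane | C[C@]1(CCC=C)COC(C)(C)O1 | intermediate
6 | ozone | [O-][O+]=O | starting material
7 | ozonide of 5 (3-substituted 1,2,4-trioxolane) | C[C@]1(CCC2OOCO2)COC(C)(C)O1 | intermediate
8 | (S)-3-(2,2,4-trimethyl-1,3-dioxolan-4-yl)propanal | C[C@]1(CCC=O)COC(C)(C)O1 | intermediate
9 | but-3-en-2-one | CC(=O)C=C | starting material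
10 | triisopropylsilyl trifluoromethanesulfonate | CC(C)[Si](C(C)C)(C(C)C)OS(=O)(=O)C(F)(F)F | starting material
11 | 2-(triisopropylsilyloxy)buta-1,3-diene | C=CC(=C)O[Si](C(C)C)(C(C)C)C(C)C | intermediate
12 | 2,5-dimethyl-1,4-benzoquinone | CC1=CC(=O)C(C)=CC1=O | starting material
13 | cis-fused 6,8a-dimethyl-2-(triisopropylsilyloxy)-1,4,4a,8a-tetrahydronaphthalene-5,8-dione; 4a-H cis to 8a-CH3 | C1C(O[Si](C(C)C)(C(C)C)C(C)C)=CC[C@@H]2C(=O)C(C)=CC(=O)[C@@]21C | intermediate
14 | trans-fused C4a epimer of 13; 4a-H anti to 8a-CH3 | C1C(O[Si](C(C)C)(C(C)C)C(C)C)=CC[C@H]2C(=O)C(C)=CC(=O)[C@@]21C | intermediate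
15 | trans-fused 5-hydroxy-6,8a-dimethyl-2-(triisopropylsilyloxy)-4,4a,5,8a-tetrahydronaphthalen-8(1H)-one; 5-OH cis to 8a-CH3 | C1C(O[Si](C(C)C)(C(C)C)C(C)C)=CC[C@H]2[C@@H](O)C(C)=CC(=O)[C@@]21C | intermediate
16 | acetic anhydride | CC(=O)OC(C)=O | starting material
17 | 5-O-acetate of 15 | C1C(O[Si](C(C)C)(C(C)C)C(C)C)=CC[C@H]2[C@@H](OC(C)=O)C(C)=CC(=O)[C@@]21C | intermediate
18 | trans-fused 6,8a-dimethyl-2-(triisopropylsilyloxy)-4,4a,7,8a-tetrahydronaphthalen-8(1H)-one (C5=C6) | C1C(O[Si](C(C)C)(C(C)C)C(C)C)=CC[C@H]2C=C(C)CC(=O)[C@@]21C | intermediate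
19 | trans-fused 6,8a-dimethyl-2-(triisopropylsilyloxy)-4,4a,5,8a-tetrahydronaphthalen-8(1H)-one (C6=C7) | C1C(O[Si](C(C)C)(C(C)C)C(C)C)=CC[C@H]2CC(C)=CC(=O)[C@@]21C | intermediate
20 | trans-fused 6,8a-dimethyl-2-(triisopropylsilyloxy)-1,4,4a,5,8,8a-hexahydronaphthalen-8-ol; 8-OH cis to 8a-CH3 | C1C(O[Si](C(C)C)(C(C)C)C(C)C)=CC[C@H]2CC(C)=C[C@@H](O)[C@@]21C | intermediate
21 | benzyloxyacetyl chloride | O=C(Cl)COCc1ccccc1 | starting material
22 | 8-O-(benzyloxyacetyl) ester of 20 | C1C(O[Si](C(C)C)(C(C)C)C(C)C)=CC[C@H]2CC(C)=C[C@@H](OC(=O)COCc3ccccc3)[C@@]21C | intermediate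
23 | trimethylsilyl ketene acetal of 22 (OSiMe3 cis to OBn) | C1C(O[Si](C(C)C)(C(C)C)C(C)C)=CC[C@H]2CC(C)=C[C@@H](O/C(=C/OCc3ccccc3)O[Si](C)(C)C)[C@@]21C | intermediate
24 | trimethylsilyl ester of 25 | C1C(O[Si](C(C)C)(C(C)C)C(C)C)=CC[C@H]2C[C@@](C)([C@H](OCc3ccccc3)C(=O)O[Si](C)(C)C)C=C[C@@]21C | intermediate
25 | (S)-2-(benzyloxy)-2-[trans-fused 6,8a-dimethyl-2-(triisopropylsilyloxy)-1,4,4a,5,6,8a-hexahydronaphthalen-6-yl]acetic acid; side chain cis to 8a-CH3, 6-CH3 trans | C1C(O[Si](C(C)C)(C(C)C)C(C)C)=CC[C@H]2C[C@@](C)([C@H](OCc3ccccc3)C(=O)O)C=C[C@@]21C | intermediate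
26 | primary alcohol from 25, (S)-2-(benzyloxy)-2-[…-6-yl]ethanol | C1C(O[Si](C(C)C)(C(C)C)C(C)C)=CC[C@H]2C[C@@](C)([C@H](OCc3ccccc3)CO)C=C[C@@]21C | intermediate
27 | trans-fused 6-[(S)-1-(benzyloxy)-2-hydroxyethyl]-6,8a-dimethyl-4a,5,6,8a-tetrahydronaphthalen-2(1H)-one | C1C(=O)C=C[C@H]2C[C@@](C)([C@H](OCc3ccccc3)CO)C=C[C@@]21C | intermediate
28 | bis-acetate of the aldol adduct of 27 and 8 (mixture at C1 and the carbinol carbon) | C[C@]1(CCC(OC(C)=O)C2C(=O)C=C[C@H]3C[C@@](C)([C@H](OCc4ccccc4)COC(C)=O)C=C[C@@]32C)COC(C)(C)O1 | intermediate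
29 | trans-fused 1-alkylidene dienone with primary acetate (alkene geometry immaterial) | C[C@]1(CCC=C2C(=O)C=C[C@H]3C[C@@](C)([C@H](OCc4ccccc4)COC(C)=O)C=C[C@@]32C)COC(C)(C)O1 | intermediate
30 | (1R,4aS,6S,8aS)-6-[(S)-2-acetoxy-1-hydroxyethyl]-6,8a-dimethyl-1-{3-[(S)-2,2,4-trimethyl-1,3-dioxolan-4-yl]propyl}octahydronaphthalen-2(1H)-one | C[C@]1(CCC[C@H]2C(=O)CC[C@H]3C[C@@](C)([C@H](O)COC(C)=O)CC[C@@]32C)COC(C)(C)O1 | intermediate
31 | deacetylated 30 (acetonide triol) | C[C@]1(CCC[C@H]2C(=O)CC[C@H]3C[C@@](C)([C@H](O)CO)CC[C@@]32C)COC(C)(C)O1 | intermediate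
32 | (1R,4aS,6S,8aS)-6-[(1S)-1,2-dihydroxyethyl]-1-[(4S)-4,5-dihydroxy-4-methylpentyl]-6,8a-dimethyloctahydronaphthalen-2(1H)-one | C[C@@](O)(CO)CCC[C@H]1C(=O)CC[C@H]2C[C@@](C)([C@H](O)CO)CC[C@@]21C | target

**Step count.** 17 steps in total; the longest linear sequence is 14 steps (steps 4 to 17, from but-3-en-2-one). Steps 1 to 3 make the side-chain aldehyde that enters in step 15.

**Steps most likely to fail**

Step 12. The [3,3] shift has to start from a pseudo-equatorial C–O bond in a locked trans-fused ring, so it may be slow enough for the silyl ketene acetal to decompose, and leakage through the chair-like transition state would erode the configuration at the benzyloxy carbon. The fallback sets out from 20 and returns at 26. Thermal Eschenmoser–Claisen rearrangement with N,N-dimethylacetamide dimethyl acetal (xylene, 140 °C) should give the C6 quaternary N,N-dimethylacetamide F1 without any enolate or silyl intermediate. Reagent-controlled hydroxylation of its sodium enolate (NaN(SiMe3)2, then the antipode of (camphorsulfonyl)oxaziridine that gives the (S)-carbinol) would give the α-hydroxy amide F2. O-Benzylation (NaH, BnBr) gives the benzyl ether F3, and LiBHEt3 reduces the tertiary amide to the primary alcohol 26.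

Step 6. The cis/trans equilibrium may lie on the wrong side, or enolisation may be slow and accompanied by decomposition. The fallback sets out from 13, replaces steps 6 to 9 and returns at 19. Enolisation towards C4a (KN(SiMe3)2, PhNTf2, THF, −78 °C) gives the dienyl triflate F4. Palladium-catalysed formate reduction (Pd(OAc)2, PPh3, HCO2H, Et3N, DMF) gives the linear dienone F5. Hydrogenation of its γ,δ-double bond (H2, Pd/C, EtOAc, trace pyridine) should deliver hydrogen to C4a from the face opposite the angular methyl and give 19, with the ring fusion set kinetically instead of by equilibration.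

Step 15. Deprotonation at the neopentylic C1 may be slow, the enolate may merely transfer a proton to the enolisable aldehyde, or the aldolate may revert before it is acetylated. The fallback sets out from 27 and 8 and returns at 31. NaBH4 reduction of 8 gives the alcohol F6, and an Appel reaction (I2, PPh3, imidazole) gives the iodide F7. Alkylation of the dianion of 27 (LiN(iPr)2, THF/DMPU) with F7 should give the C1-alkylated enone F8, with the side chain axial and anti to the 8a-methyl. Hydrogenation as in step 16 gives the C1 epimer of 31, F9. The base stage of step 17 (K2CO3, MeOH) should then equilibrate C1 towards 31; the preference for the equatorial epimer is expected to be modest, so the minor epimer would be recycled.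

Further compounds
F1 | step 12 | 2-[trans-fused 6,8a-dimethyl-2-(triisopropylsilyloxy)-1,4,4a,5,6,8a-hexahydronaphthalen-6-yl]-N,N-dimethylacetamide | C1C(O[Si](C(C)C)(C(C)C)C(C)C)=CC[C@H]2C[C@@](C)(CC(=O)N(C)C)C=C[C@@]21C
F2 | step 12 | (S)-2-hydroxy derivative of F1 | C1C(O[Si](C(C)C)(C(C)C)C(C)C)=CC[C@H]2C[C@@](C)([C@H](O)C(=O)N(C)C)C=C[C@@]21C
F3 | step 12 | (S)-2-(benzyloxy) derivative of F1 | C1C(O[Si](C(C)C)(C(C)C)C(C)C)=CC[C@H]2C[C@@](C)([C@H](OCc3ccccc3)C(=O)N(C)C)C=C[C@@]21C
F4 | step 6 | dienyl triflate of 13 (C4a=C5, triflate on C5) | C1C(O[Si](C(C)C)(C(C)C)C(C)C)=CCC2=C(OS(=O)(=O)C(F)(F)F)C(C)=CC(=O)[C@@]21C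
F5 | step 6 | 6,8a-dimethyl-2-(triisopropylsilyloxy)-4,8a-dihydronaphthalen-8(1H)-one (C4a=C5 and C6=C7) | C1C(O[Si](C(C)C)(C(C)C)C(C)C)=CCC2=CC(C)=CC(=O)[C@@]21C
F6 | step 15 | (S)-3-(2,2,4-trimethyl-1,3-dioxolan-4-yl)propan-1-ol | C[C@]1(CCCO)COC(C)(C)O1
F7 | step 15 | (S)-4-(3-iodopropyl)-2,2,4-trimethyl-1,3-dioxolane | C[C@]1(CCCI)COC(C)(C)O1
F8 | step 15 | C1-alkylated enone from 27 and F7 (side chain anti to 8a-CH3) | C[C@]1(CCC[C@@H]2C(=O)C=C[C@H]3C[C@@](C)([C@H](OCc4ccccc4)CO)C=C[C@@]32C)COC(C)(C)O1
F9 | step 15 | C1 epimer of 31 | C[C@]1(CCC[C@@H]2C(=O)CC[C@H]3C[C@@](C)([C@H](O)CO)CC[C@@]32C)COC(C)(C)O1
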